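**Retrosynthetic overview**
1. Target 13 ⇒ C6–CH(CH3)Ar bond: 7,4'-di-O-benzyl-aromadendrin 9 plus the p-quinone methide of 1-(4-hydroxyphenyl)ethanol (catalyst-controlled Friedel–Crafts ortho to the chelated 5-OH, sets 1R), then debenzylation.
2. Dihydroflavonol 8 ⇒ 2'-hydroxychalcone 4 in one pot, in the order chalcone isomerase → flavanone 3-hydroxylase: asymmetric oxa-Michael closure (O1–C2, sets C2), then enol ether oxidation (sets C3 trans).
3. Chalcone 4 ⇒ Claisen–Schmidt condensation of di-O-benzyl phloroacetophenone 2 with 4-benzyloxybenzaldehyde 3.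
4. Ring order: rings A and B are bought; the pyranone C ring is the only ring formed (step 3), and the side chain is attached after it, so the 6- versus 8-position question never arises at the cyclisation.

Assumption: the absolute sense of induction of the two organocatalysts has not been demonstrated on these substrates; the quinine- and quinidine-derived squaramides and both hands of TRIP are commercial, and the route is written for the squaramide that gives 5 and the TRIP enantiomer that gives 12.

**Route**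

Step 1
Reactants: 1 1-(2,4,6-trihydroxyphenyl)ethan-1-one (phloroacetophenone)
Product: 2 1-[2,4-bis(benzyloxy)-6-hydroxyphenyl]ethan-1-one
Conditions: BnBr (2.1 equiv), K2CO3 (2.2 equiv), DMF, 0 °C → rt
Reagents that add atoms: benzyl bromide, BrCc1ccccc1
Why: Williamson etherification takes the 4-OH and one of the two equivalent ortho OH groups, while the remaining ortho OH is locked in the hydrogen bond to the acetyl C=O and stays free.

Step 2
Reactants: 2 1-[2,4-bis(benzyloxy)-6-hydroxyphenyl]ethan-1-one; 3 4-(benzyloxy)benzaldehyde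
Product: 4 (E)-1-[2,4-bis(benzyloxy)-6-hydroxyphenyl]-3-[4-(benzyloxy)phenyl]prop-2-en-1-one
Conditions: KOH (50 % aq.), EtOH/THF, rt, 36 h; then AcOH to pH 5
Reagents that add atoms: none
Why: Claisen–Schmidt condensation (crossed aldol of the methyl ketone with a non-enolisable aldehyde, then E1cB dehydration) gives the (E)-chalcone, which stays open as its phenoxide in strong base.

Step 3
Reactants: 4 (E)-1-[2,4-bis(benzyloxy)-6-hydroxyphenyl]-3-[4-(benzyloxy)phenyl]prop-2-en-1-one
Product: 8 (2R,3R)-5,7-bis(benzyloxy)-2-[4-(benzyloxy)phenyl]-3-hydroxychroman-4-one, via (2S)-flavanone 5 (not isolated), via silyl enol ether 6 (not isolated), via silyloxy epoxide 7 (not isolated)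
Conditions: quinine- or quinidine-derived bifunctional squaramide (10 mol %, pseudoenantiomer chosen for the 2S configuration of 5), PhMe, rt, 48 h; then CH2Cl2, Et3N (1.6 equiv), TMSOTf (1.5 equiv), −20 °C; then DMDO (2 equiv, acetone), −40 → 0 °C; then aq. citric acid, MeOH, 0 °C
Reagents that add atoms: dimethyldioxirane, CC1(C)OO1 (the 3-OH oxygen); trimethylsilyl trifluoromethanesulfonate, C[Si](C)(C)OS(=O)(=O)C(F)(F)F (SiMe3 in 6 and 7 only, lost on work-up)
Why: Proposed new method: the quinuclidine of the catalyst deprotonates the 2'-OH while the squaramide binds the enone C=O, so 6-endo oxa-Michael addition closes the ring and sets C2 as 2S (closest known reaction: cinchona (thio)urea-catalysed intramolecular oxa-Michael cyclisation to flavanones), soft enolisation then fixes this centre as the silyl enol ether without a free enolate that could reopen the ring, and Rubottom oxidation with DMDO attacks the face anti to the 2-aryl group so that hydrolysis of the silyloxy epoxide gives the 2,3-trans (2R,3R) ketol, which is also the thermodynamic C3 epimer.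

Step 4
Reactants: 8 (2R,3R)-5,7-bis(benzyloxy)-2-[4-(benzyloxy)phenyl]-3-hydroxychroman-4-one
Product: 9 (2R,3R)-7-(benzyloxy)-2-[4-(benzyloxy)phenyl]-3,5-dihydroxychroman-4-one
Conditions: BCl3 (2.5 equiv), CH2Cl2, −78 → −40 °C; then MeOH, aq. NaHCO3
Reagents that add atoms: none
Why: Chelation-controlled Lewis-acid dealkylation, in which BCl3 bridges the C4 carbonyl and the peri 5-benzyloxy oxygen so that chloride cleaves only this benzyl ether and leaves the 7- and 4'-benzyl ethers and both stereocentres untouched at low temperature.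

Step 5
Reactants: 9 (2R,3R)-7-(benzyloxy)-2-[4-(benzyloxy)phenyl]-3,5-dihydroxychroman-4-one; 10 1-(4-hydroxyphenyl)ethan-1-ol (racemic)
Product: 12 (2R,3R)-7-(benzyloxy)-2-[4-(benzyloxy)phenyl]-3,5-dihydroxy-6-[(1R)-1-(4-hydroxyphenyl)ethyl]chroman-4-one, via p-quinone methide 11 (not isolated)
Conditions: TRIP (10 mol %, enantiomer chosen for the required 1R centre), 10 (1.5 equiv, slow addition), 5 Å MS, CH2Cl2, 0 °C → rt
Reagents that add atoms: none
Why: Proposed new method: the chiral phosphoric acid dehydrates 10 to the p-quinone methide 11 and holds it in a hydrogen-bonded contact pair while the enol-like C5–OH/C4=O unit makes C6 (the only ring carbon ortho to a free phenol, C8 being flanked by two ether oxygens) the nucleophilic site, so 1,6-conjugate addition (Friedel–Crafts alkylation) occurs at C6 on the catalyst-selected face of the ethylidene carbon to give 1R; closest known reaction: phosphoric acid-catalysed enantioselective 1,6-addition of phenols, naphthols and indoles to p-quinone methides generated in situ from p-hydroxybenzyl alcohols.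

Step 6
Reactants: 12 (2R,3R)-7-(benzyloxy)-2-[4-(benzyloxy)phenyl]-3,5-dihydroxy-6-[(1R)-1-(4-hydroxyphenyl)ethyl]chroman-4-one
Product: 13 (2R,3R)-3,5,7-trihydroxy-2-(4-hydroxyphenyl)-6-[(1R)-1-(4-hydroxyphenyl)ethyl]chroman-4-one
Conditions: H2 (1 atm), 10 % Pd/C, EtOAc/MeOH, rt
Reagents that add atoms: none
Why: Pd-catalysed hydrogenolysis removes the two O-benzyl ethers under neutral conditions that leave the aryl ketone, the cyclic C2–O bond, the diarylethane centre and the trans-ketol unchanged.

**Compound list**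
1 | 1-(2,4,6-trihydroxyphenyl)ethan-1-one (phloroacetophenone) | CC(=O)c1c(O)cc(O)cc1O | starting material
2 | 1-[2,4-bis(benzyloxy)-6-hydroxyphenyl]ethan-1-one | CC(=O)c1c(O)cc(OCc2ccccc2)cc1OCc1ccccc1 | intermediate
3 | 4-(benzyloxy)benzaldehyde | O=Cc1ccc(OCc2ccccc2)cc1 | starting material
4 | (E)-1-[2,4-bis(benzyloxy)-6-hydroxyphenyl]-3-[4-(benzyloxy)phenyl]prop-2-en-1-one | O=C(/C=C/c1ccc(OCc2ccccc2)cc1)c1c(O)cc(OCc2ccccc2)cc1OCc1ccccc1 | intermediate
5 | (2S)-5,7-bis(benzyloxy)-2-[4-(benzyloxy)phenyl]chroman-4-one | O=C1C[C@@H](c2ccc(OCc3ccccc3)cc2)Oc2cc(OCc3ccccc3)cc(OCc3ccccc3)c12 | intermediate (not isolated)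
6 | (2S)-5,7-bis(benzyloxy)-2-[4-(benzyloxy)phenyl]-4-[(trimethylsilyl)oxy]-2H-chromene | C[Si](C)(C)OC1=C[C@@H](c2ccc(OCc3ccccc3)cc2)Oc2cc(OCc3ccccc3)cc(OCc3ccccc3)c12 | intermediate (not isolated)
7 | (2R,3R,4R)-5,7-bis(benzyloxy)-2-[4-(benzyloxy)phenyl]-3,4-epoxy-4-[(trimethylsilyl)oxy]chromane, oxirane oxygen trans to the 2-aryl group | C[Si](C)(C)O[C@@]12O[C@@H]1[C@@H](c1ccc(OCc3ccccc3)cc1)Oc1cc(OCc3ccccc3)cc(OCc3ccccc3)c12 | intermediate (not isolated)
8 | (2R,3R)-5,7-bis(benzyloxy)-2-[4-(benzyloxy)phenyl]-3-hydroxychroman-4-one | O=C1[C@H](O)[C@@H](c2ccc(OCc3ccccc3)cc2)Oc2cc(OCc3ccccc3)cc(OCc3ccccc3)c12 | intermediate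
9 | (2R,3R)-7-(benzyloxy)-2-[4-(benzyloxy)phenyl]-3,5-dihydroxychroman-4-one | O=C1[C@H](O)[C@@H](c2ccc(OCc3ccccc3)cc2)Oc2cc(OCc3ccccc3)cc(O)c12 | intermediate
10 | 1-(4-hydroxyphenyl)ethan-1-ol (racemic) | CC(O)c1ccc(O)cc1 | starting material
11 | 4-ethylidenecyclohexa-2,5-dien-1-one (p-quinone methide) | CC=C1C=CC(=O)C=C1 | intermediate (not isolated)
12 | (2R,3R)-7-(benzyloxy)-2-[4-(benzyloxy)phenyl]-3,5-dihydroxy-6-[(1R)-1-(4-hydroxyphenyl)ethyl]chroman-4-one | C[C@H](c1ccc(O)cc1)c1c(OCc2ccccc2)cc2c(c1O)C(=O)[C@H](O)[C@@H](c1ccc(OCc3ccccc3)cc1)O2 | intermediate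
13 | (2R,3R)-3,5,7-trihydroxy-2-(4-hydroxyphenyl)-6-[(1R)-1-(4-hydroxyphenyl)ethyl]chroman-4-one | C[C@H](c1ccc(O)cc1)c1c(O)cc2c(c1O)C(=O)[C@H](O)[C@@H](c1ccc(O)cc1)O2 | target

**Summary**
Total step count: 6. Longest linear sequence: 6 steps (1 → 2 → 4 → 8 → 9 → 12 → 13).

**Steps most likely to fail and their fallbacks**

Step 3 (the one-pot ring closure and hydroxylation) is the largest risk. The unactivated chalcone may cyclise slowly or with low enantiomeric excess, and the flavanone can racemise by ring reopening before it is trapped. The fallback sets out from 4 and abandons the conjugate-addition closure for an epoxide opening. The 2'-OH is capped (MOMCl, NaH, DMF) to give (E)-1-[2,4-bis(benzyloxy)-6-(methoxymethoxy)phenyl]-3-[4-(benzyloxy)phenyl]prop-2-en-1-one F1. Juliá–Colonna epoxidation (poly-L-leucine, urea·H2O2, DBU, THF) gives the epoxy ketone [(2R,3S)-3-[4-(benzyloxy)phenyl]oxiran-2-yl][2,4-bis(benzyloxy)-6-(methoxymethoxy)phenyl]methanone F2. HCl in MeOH at 45 °C then removes the MOM group, and the freed phenol opens the oxirane 6-endo at the benzylic carbon with inversion. The route is rejoined at 8.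

Step 5 (the quinone methide alkylation) is the second risk. The acyl-deactivated ring may react slowly, some C8 attack may occur, and the facial control over a methyl-substituted quinone methide is untested. The fallback sets out from 9 and builds the stereocentre by reduction instead of C–C bond formation. Iodination ortho to the chelated 5-OH (NIS, or BnMe3N·ICl2/CaCO3) gives (2R,3R)-7-(benzyloxy)-2-[4-(benzyloxy)phenyl]-3,5-dihydroxy-6-iodochroman-4-one F3. Suzuki–Miyaura coupling with 4-[1-(4,4,5,5-tetramethyl-1,3,2-dioxaborolan-2-yl)ethenyl]phenol (Pd(OAc)2/SPhos, KF, THF) gives the 1,1-diarylethylene (2R,3R)-7-(benzyloxy)-2-[4-(benzyloxy)phenyl]-3,5-dihydroxy-6-[1-(4-hydroxyphenyl)ethenyl]chroman-4-one F4. Chiral phosphoric acid-catalysed transfer hydrogenation with a Hantzsch ester, through the p-quinone methide formed on protonation of the alkene, then sets the 1R centre. The route is rejoined at 12.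

Step 4 (selective 5-O-debenzylation) is the third risk. BCl3 may be diverted by the 3-OH/C4=O chelate, over-cleave the other benzyl ethers, or ionise the C2–O bond and epimerise C2. The fallback sets out from 8 and replaces selective deprotection by global deprotection and selective re-protection. Hydrogenolysis (H2, Pd/C, EtOAc/MeOH) gives (2R,3R)-3,5,7-trihydroxy-2-(4-hydroxyphenyl)chroman-4-one (aromadendrin) F5. Benzylation of its two most acidic phenols (BnBr 2.0 equiv, K2CO3, acetone, rt, under argon) leaves the chelated 5-OH and the secondary 3-OH free. The route is rejoined at 9.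

**Further compounds**
F1 | step 3 | (E)-1-[2,4-bis(benzyloxy)-6-(methoxymethoxy)phenyl]-3-[4-(benzyloxy)phenyl]prop-2-en-1-one | COCOc1cc(OCc2ccccc2)cc(OCc2ccccc2)c1C(=O)/C=C/c1ccc(OCc2ccccc2)cc1
F2 | step 3 | [(2R,3S)-3-[4-(benzyloxy)phenyl]oxiran-2-yl][2,4-bis(benzyloxy)-6-(methoxymethoxy)phenyl]methanone | COCOc1cc(OCc2ccccc2)cc(OCc2ccccc2)c1C(=O)[C@@H]1O[C@H]1c1ccc(OCc2ccccc2)cc1
F3 | step 5 | (2R,3R)-7-(benzyloxy)-2-[4-(benzyloxy)phenyl]-3,5-dihydroxy-6-iodochroman-4-one | O=C1[C@H](O)[C@@H](c2ccc(OCc3ccccc3)cc2)Oc2cc(OCc3ccccc3)c(I)c(O)c12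
F4 | step 5 | (2R,3R)-7-(benzyloxy)-2-[4-(benzyloxy)phenyl]-3,5-dihydroxy-6-[1-(4-hydroxyphenyl)ethenyl]chroman-4-one | C=C(c1ccc(O)cc1)c1c(OCc2ccccc2)cc2c(c1O)C(=O)[C@H](O)[C@@H](c1ccc(OCc3ccccc3)cc1)O2
F5 | step 4 | (2R,3R)-3,5,7-trihydroxy-2-(4-hydroxyphenyl)chroman-4-one (aromadendrin) | O=C1[C@H](O)[C@@H](c2ccc(O)cc2)Oc2cc(O)cc(O)c12
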